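**Plan**

- Cuts (labdane numbering C1–C20): the two acetates; C11–C12 (allyl–alkyl coupling of a C15 drimadiene with a C5 allyl bromide made from methyl (R)-glycerate acetonide); C9=C11, C8–CH3 and the C7=C8 unsaturation (back to a trans-decalone); C2–C3 of ring A (ring-closing metathesis); C10–C1 (allylation) and C4–C5 (prenyl Grignard).
- Forward: ring B is bought as 3-ethoxy-2-methylcyclohex-2-enone; the C4 unit is put on C5 and the allyl group on C10; ring A is closed at C2–C3 and saturated; C8–CH3, C7=C8 and C9=C11 follow; the side chain is joined last.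
- Enabling feature: in triene 6 the allyl group on quaternary C10 and the vinyl group on the gem-dimethyl carbon C4 sit on the adjacent ring-B carbons C10 and C5 (C5 still sp2), so C2 and C3 are within reach and close ring A as a cyclohexene.
- Stereochemistry: C10 from the Pd/(R)-t-BuPHOX decarboxylative allylation; C5 (trans fusion) and C9 from hydrogenation and hydroboration on the face opposite the axial C10 methyl; C14 from the chiral pool.

Key step: step 4

Remark: ketone 10 is drawn as its equatorial C8 epimer, but either epimer serves, because C8 becomes sp2 in step 7.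

**Step 1**
Reactants: 1 3-ethoxy-2-methylcyclohex-2-en-1-one
Product: 3 2-methyl-3-(2-methylbut-3-en-2-yl)cyclohex-2-en-1-one, via Grignard adduct 2 (not isolated)
Conditions: Me2C=CHCH2MgCl (1.5 equiv), THF, −78 → 0 °C; then 1 M HCl, 25 °C
Reagents that add atoms: prenylmagnesium chloride, CC(C)=CC[Mg]Cl
Why: Stork–Danheiser transposition: the allylic Grignard reagent should add 1,2 to the vinylogous-ester carbonyl through its γ (tertiary) terminus by a six-membered SE2′ transition state, and acid hydrolysis of the enol ether with loss of the tertiary hydroxyl should give the transposed enone carrying the C4 gem-dimethyl/vinyl unit on C5; no stereocentre is formed.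

**Step 2**
Reactants: 3 2-methyl-3-(2-methylbut-3-en-2-yl)cyclohex-2-en-1-one
Product: 5 2-methyl-3-(2-methylbut-3-en-2-yl)cyclohexa-1,3-dien-1-yl prop-2-en-1-yl carbonate, via potassium dienolate 4 (not isolated)
Conditions: KOt-Bu (1.05 equiv), THF, 0 °C; then ClCO2CH2CH=CH2, −78 °C
Reagents that add atoms: allyl chloroformate, C=CCOC(Cl)=O
Why: Thermodynamic dienolate formation and O-acylation: under equilibrating conditions γ-deprotonation at C6 should give the through-conjugated dienolate rather than the cross-conjugated C8 enolate, and the hard chloroformate should acylate it on oxygen to give the enol carbonate; no stereocentre is formed.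

**Step 3**
Reactants: 5 2-methyl-3-(2-methylbut-3-en-2-yl)cyclohexa-1,3-dien-1-yl prop-2-en-1-yl carbonate
Product: 6 (2S)-2-methyl-3-(2-methylbut-3-en-2-yl)-2-(prop-2-en-1-yl)cyclohex-3-en-1-one
Conditions: Pd2(dba)3 (2.5 mol %), (R)-t-BuPHOX (6 mol %), THF, 25 °C
Reagents that add atoms: none
Why: Decarboxylative asymmetric allylic alkylation (enantioselective Tsuji allylation): zerovalent palladium should ionise the allyl carbonate, loss of CO2 leaves a π-allylpalladium dienolate that couples at the α-carbon C10 as in deconjugative enone alkylation, and the (R)-t-BuPHOX ligand is expected to select the enolate face that gives C10 as S, by analogy with 2-methylcyclohexanone enol carbonates.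

**Step 4**
Reactants: 6 (2S)-2-methyl-3-(2-methylbut-3-en-2-yl)-2-(prop-2-en-1-yl)cyclohex-3-en-1-one
Product: 7 (8aS)-5,5,8a-trimethyl-3,5,8,8a-tetrahydronaphthalen-1(2H)-one
Conditions: RuCl2(H2IMes)(PCy3)(=CHPh) (second-generation Grubbs catalyst, 5 mol %), CH2Cl2 (0.01 M), 40 °C
Reagents that add atoms: none
Why: Ring-closing olefin metathesis: the ruthenium carbene should load onto the unhindered allyl terminus (C2), add across the vinyl group on C4 in an intramolecular [2+2] step, and the ruthenacyclobutane should cyclorevert to the C2=C3 alkene with loss of ethene, which drives the reaction. The closest known reaction type is the ring-closing metathesis of 1,7-dienes to cyclohexenes that carry a quaternary allylic carbon. Ring A (C10–C1–C2=C3–C4–C5) is the only ring closed, as a six-membered carbocycle formed by joining the two terminal alkene carbons of arms held on the adjacent carbons C10 and C5. No stereocentre is created; C10 (S, from step 3) is quaternary and cannot epimerise, and C5 stays sp2 until step 5. The step needs cyclisation to outrun cross-metathesis and must leave C5=C6 untouched: the sp2 C5 holds C4 in the plane of ring B next to the C10 allyl group, the C4 gem-dimethyl group and the quaternary C10 favour the reactive rotamer (Thorpe–Ingold effect), and the trisubstituted C5=C6 bond, flanked by two fully substituted carbons, should be inert to the catalyst.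

**Step 5**
Reactants: 7 (8aS)-5,5,8a-trimethyl-3,5,8,8a-tetrahydronaphthalen-1(2H)-one
Product: 8 (4aS,8aS)-5,5,8a-trimethyloctahydronaphthalen-1(2H)-one
Conditions: H2 (4 atm), Pd/C (10 %), EtOH–AcOH, 25 °C
Reagents that add atoms: none
Why: Heterogeneous catalytic hydrogenation: the disubstituted C2=C3 bond should be reduced readily and the hindered C5=C6 bond should take up hydrogen from the α face, opposite the C10 methyl and the β-methyl on C4, which sets C5 (S) and the trans ring fusion, as is known for 4,4,10-trimethyl-Δ5-octalins.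

**Step 6**
Reactants: 8 (4aS,8aS)-5,5,8a-trimethyloctahydronaphthalen-1(2H)-one
Product: 10 (2R,4aS,8aS)-2,5,5,8a-tetramethyloctahydronaphthalen-1(2H)-one, via lithium enolate 9 (not isolated)
Conditions: LiN(i-Pr)2, THF, −78 °C; then MeI, −78 → 0 °C
Reagents that add atoms: iodomethane, CI
Why: Enolate C-alkylation: only C8 carries α-hydrogens (C10 is quaternary), so a single enolate should form and be methylated; the configuration of the new C8 centre is of no consequence because it becomes sp2 in step 7.

**Step 7**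
Reactants: 10 (2R,4aS,8aS)-2,5,5,8a-tetramethyloctahydronaphthalen-1(2H)-one
Product: 12 (4aS,8aS)-2,5,5,8a-tetramethyl-4a,5,6,7,8,8a-hexahydronaphthalen-1(4H)-one, via silyl enol ether 11 (not isolated)
Conditions: Me3SiOTf, Et3N, CH2Cl2, 0 °C; then Pd(OAc)2 (1.1 equiv), MeCN, 25 °C
Reagents that add atoms: none
Why: Saegusa–Ito oxidation: the only possible silyl enol ether (C8=C9) should be palladated by Pd(OAc)2 and β-hydride elimination of a ring C7–H should give the endocyclic C7=C8 enone; the C8 stereocentre is removed.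

**Step 8**
Reactants: 12 (4aS,8aS)-2,5,5,8a-tetramethyl-4a,5,6,7,8,8a-hexahydronaphthalen-1(4H)-one
Product: 13 (4aS,8aS)-2,5,5,8a-tetramethyl-1-methylidene-1,4,4a,5,6,7,8,8a-octahydronaphthalene
Conditions: Ph3PCH3Br, KOt-Bu, toluene, 90 °C
Reagents that add atoms: methyltriphenylphosphonium bromide, C[P+](c1ccccc1)(c1ccccc1)c1ccccc1.[Br-]
Why: Wittig methylenation under the forcing conditions used for hindered ketones: the ylide should add 1,2 to the C9 carbonyl, which has no α-hydrogen on the C10 side, to give the C9=C11 exocyclic alkene; no stereocentre is formed.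

**Step 9**
Reactants: 14 methyl (4R)-2,2-dimethyl-1,3-dioxolane-4-carboxylate
Product: 16 {2-[(4S)-2,2-dimethyl-1,3-dioxolan-4-yl]prop-2-en-1-yl}trimethylsilane, via bis-silyl carbinol 15 (not isolated)
Conditions: Me3SiCH2MgCl (3 equiv), CeCl3, THF, −78 → 25 °C; then SiO2, CH2Cl2, 25 °C
Reagents that add atoms: (trimethylsilyl)methylmagnesium chloride, C[Si](C)(C)C[Mg]Cl
Why: Double addition of the cerium-modified Grignard reagent to the ester followed by Peterson elimination of one β-silyl group from the tertiary carbinol should give the 2-substituted allylsilane; the weakly basic organocerium reagent should leave the α-alkoxy stereocentre (C14) untouched.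

**Step 10**
Reactants: 16 {2-[(4S)-2,2-dimethyl-1,3-dioxolan-4-yl]prop-2-en-1-yl}trimethylsilane
Product: 17 (4S)-4-(3-bromoprop-1-en-2-yl)-2,2-dimethyl-1,3-dioxolane
Conditions: NBS, propylene oxide, CH2Cl2, −78 °C
Reagents that add atoms: N-bromosuccinimide, O=C1CCC(=O)N1Br
Why: Electrophilic bromodesilylation of an allylsilane (SE2′): bromine should add to the terminal alkene carbon and the β-silyl cation should lose silicon, and because the allyl unit is 2-substituted both termini are equivalent and a single allyl bromide results; C14 is not involved.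

**Step 11**
Reactants: 13 (4aS,8aS)-2,5,5,8a-tetramethyl-1-methylidene-1,4,4a,5,6,7,8,8a-octahydronaphthalene; 17 (4S)-4-(3-bromoprop-1-en-2-yl)-2,2-dimethyl-1,3-dioxolane
Product: 19 (4S)-2,2-dimethyl-4-{4-[(1S,4aS,8aS)-2,5,5,8a-tetramethyl-1,4,4a,5,6,7,8,8a-octahydronaphthalen-1-yl]but-1-en-2-yl}-1,3-dioxolane, via alkylborane 18 (not isolated)
Conditions: 9-BBN, THF, 60 °C; then KOt-Bu, CuOAc (10 mol %), 17, THF, 40 °C
Reagents that add atoms: none
Why: Hydroboration followed by copper-catalysed allyl–alkyl coupling of a B-alkyl-9-BBN with an allylic halide: 9-BBN should add to the less hindered 1,1-disubstituted C9=C11 bond with boron on C11 from the α face, opposite the axial C10 methyl, which sets C9 (S, H α), and the alkoxide-activated borane should transfer the alkyl group to copper and substitute the allylic bromide (SN2 and SN2′ give the same product for this 2-substituted allyl unit).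

**Step 12**
Reactants: 19 (4S)-2,2-dimethyl-4-{4-[(1S,4aS,8aS)-2,5,5,8a-tetramethyl-1,4,4a,5,6,7,8,8a-octahydronaphthalen-1-yl]but-1-en-2-yl}-1,3-dioxolane
Product: 20 (2S)-3-methylidene-5-[(1S,4aS,8aS)-2,5,5,8a-tetramethyl-1,4,4a,5,6,7,8,8a-octahydronaphthalen-1-yl]pentane-1,2-diol
Conditions: AcOH–H2O (4:1), 40 °C
Reagents that add atoms: none
Why: Acid-catalysed acetal hydrolysis: mild aqueous acetic acid should cleave the isopropylidene acetal without moving the C7=C8 or C13=C16 alkenes, and no bond to C14 is broken.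

**Step 13**
Reactants: 20 (2S)-3-methylidene-5-[(1S,4aS,8aS)-2,5,5,8a-tetramethyl-1,4,4a,5,6,7,8,8a-octahydronaphthalen-1-yl]pentane-1,2-diol
Product: 21 (2S)-3-methylidene-5-[(1S,4aS,8aS)-2,5,5,8a-tetramethyl-1,4,4a,5,6,7,8,8a-octahydronaphthalen-1-yl]pentane-1,2-diyl diacetate
Conditions: Ac2O, pyridine, DMAP (cat.), CH2Cl2, 25 °C
Reagents that add atoms: acetic anhydride, CC(=O)OC(C)=O
Why: DMAP-catalysed O-acylation of the primary and the secondary allylic hydroxyl groups, with retention at C14, should give the target.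

**Compound list**

1 | 3-ethoxy-2-methylcyclohex-2-en-1-one | CCOC1=C(C)C(=O)CCC1 | starting material
2 | 3-ethoxy-2-methyl-1-(2-methylbut-3-en-2-yl)cyclohex-2-en-1-ol (racemic, formed as its magnesium alkoxide, not isolated) | CCOC1=C(C)C(O)(CCC1)C(C)(C)C=C | intermediate
3 | 2-methyl-3-(2-methylbut-3-en-2-yl)cyclohex-2-en-1-one | O=C1CCCC(C(C)(C)C=C)=C1C | intermediate
4 | potassium 2-methyl-3-(2-methylbut-3-en-2-yl)cyclohexa-1,3-dien-1-olate (not isolated) | [K+].[O-]C1=C(C)C(C(C)(C)C=C)=CCC1 | intermediate
5 | 2-methyl-3-(2-methylbut-3-en-2-yl)cyclohexa-1,3-dien-1-yl prop-2-en-1-yl carbonate | C=CCOC(=O)OC1=C(C)C(C(C)(C)C=C)=CCC1 | intermediate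
6 | (2S)-2-methyl-3-(2-methylbut-3-en-2-yl)-2-(prop-2-en-1-yl)cyclohex-3-en-1-one | O=C1CCC=C(C(C)(C)C=C)[C@]1(C)CC=C | intermediate
7 | (8aS)-5,5,8a-trimethyl-3,5,8,8a-tetrahydronaphthalen-1(2H)-one | O=C1CCC=C2C(C)(C)C=CC[C@]12C | intermediate
8 | (4aS,8aS)-5,5,8a-trimethyloctahydronaphthalen-1(2H)-one | O=C1CCC[C@H]2C(C)(C)CCC[C@]12C | intermediate
9 | lithium (4aS,8aS)-5,5,8a-trimethyl-3,4,4a,5,6,7,8,8a-octahydronaphthalen-1-olate (not isolated) | [Li+].[O-]C1=CCC[C@H]2C(C)(C)CCC[C@]12C | intermediate
10 | (2R,4aS,8aS)-2,5,5,8a-tetramethyloctahydronaphthalen-1(2H)-one | O=C1[C@H](C)CC[C@H]2C(C)(C)CCC[C@]12C | intermediate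
11 | trimethyl{[(4aS,8aS)-2,5,5,8a-tetramethyl-3,4,4a,5,6,7,8,8a-octahydronaphthalen-1-yl]oxy}silane (not isolated) | C[Si](C)(C)OC1=C(C)CC[C@H]2C(C)(C)CCC[C@]12C | intermediate
12 | (4aS,8aS)-2,5,5,8a-tetramethyl-4a,5,6,7,8,8a-hexahydronaphthalen-1(4H)-one | O=C1C(C)=CC[C@H]2C(C)(C)CCC[C@]12C | intermediate
13 | (4aS,8aS)-2,5,5,8a-tetramethyl-1-methylidene-1,4,4a,5,6,7,8,8a-octahydronaphthalene (drima-7,9(11)-diene) | C=C1C(C)=CC[C@H]2C(C)(C)CCC[C@]12C | intermediate
14 | methyl (4R)-2,2-dimethyl-1,3-dioxolane-4-carboxylate | COC(=O)[C@H]1COC(C)(C)O1 | starting material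
15 | 2-[(4R)-2,2-dimethyl-1,3-dioxolan-4-yl]-1,3-bis(trimethylsilyl)propan-2-ol (not isolated) | C[Si](C)(C)CC(O)(C[Si](C)(C)C)[C@H]1COC(C)(C)O1 | intermediate
16 | {2-[(4S)-2,2-dimethyl-1,3-dioxolan-4-yl]prop-2-en-1-yl}trimethylsilane | C[Si](C)(C)CC(=C)[C@H]1COC(C)(C)O1 | intermediate
17 | (4S)-4-(3-bromoprop-1-en-2-yl)-2,2-dimethyl-1,3-dioxolane | BrCC(=C)[C@H]1COC(C)(C)O1 | intermediate
18 | 9-{[(1S,4aS,8aR)-2,5,5,8a-tetramethyl-1,4,4a,5,6,7,8,8a-octahydronaphthalen-1-yl]methyl}-9-borabicyclo[3.3.1]nonane (not isolated) | C(B3C4CCCC3CCC4)[C@H]1C(C)=CC[C@H]2C(C)(C)CCC[C@]12C | intermediate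
19 | (4S)-2,2-dimethyl-4-{4-[(1S,4aS,8aS)-2,5,5,8a-tetramethyl-1,4,4a,5,6,7,8,8a-octahydronaphthalen-1-yl]but-1-en-2-yl}-1,3-dioxolane | C=C(CC[C@H]1C(C)=CC[C@H]2C(C)(C)CCC[C@]12C)[C@H]3COC(C)(C)O3 | intermediate
20 | (2S)-3-methylidene-5-[(1S,4aS,8aS)-2,5,5,8a-tetramethyl-1,4,4a,5,6,7,8,8a-octahydronaphthalen-1-yl]pentane-1,2-diol | C=C(CC[C@H]1C(C)=CC[C@H]2C(C)(C)CCC[C@]12C)[C@@H](CO)O | intermediate
21 | (2S)-3-methylidene-5-[(1S,4aS,8aS)-2,5,5,8a-tetramethyl-1,4,4a,5,6,7,8,8a-octahydronaphthalen-1-yl]pentane-1,2-diyl diacetate | C=C(CC[C@H]1C(C)=CC[C@H]2C(C)(C)CCC[C@]12C)[C@@H](COC(C)=O)OC(C)=O | target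

**Count**

Total steps: 13. Longest linear sequence: 11 (steps 1–8 and 11–13); steps 9–10 prepare the side-chain fragment.

**Steps most likely to fail**

1. Step 3. The process at risk is face selection on a hindered dienolate, together with possible allylation at the γ-carbon C6 instead of C10. The fallback sets the quaternary centre by desymmetrisation instead of catalytic enolate allylation; it sets out from 1 and returns at 6. Hydrolysis of 1 with aqueous HCl should give 2-methylcyclohexane-1,3-dione F1. C-Allylation (allyl acetate, Pd(PPh3)4, Et3N) should give 2-methyl-2-(prop-2-en-1-yl)cyclohexane-1,3-dione F2. Corey–Bakshi–Shibata reduction with the (S)-Me-oxazaborolidine and catecholborane, with hydride delivered anti to the allyl group, is expected to give (2R,3R)-3-hydroxy-2-methyl-2-(prop-2-en-1-yl)cyclohexan-1-one F3; the minor carbinol diastereomer, which carries the opposite quaternary configuration, is removed by chromatography. Prenylmagnesium chloride should add through its γ-terminus to the remaining ketone to give (1R,2R)-2-methyl-3-(2-methylbut-3-en-2-yl)-2-(prop-2-en-1-yl)cyclohexane-1,3-diol F4. Dess–Martin oxidation of the secondary alcohol should give (2S)-3-hydroxy-2-methyl-3-(2-methylbut-3-en-2-yl)-2-(prop-2-en-1-yl)cyclohexan-1-one F5. Dehydration of the tertiary alcohol with SOCl2/pyridine, for which only C6 offers β-hydrogens, should give 6.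

2. Step 11. The process at risk is slow or face-unselective hydroboration of the hindered conjugated diene, or failure of the boron-to-copper transfer of the β-branched alkyl group. The fallback goes through an isolated alcohol and a Grignard reagent; it sets out from 13 and returns at 19. Borane 18 is oxidised with NaOH/H2O2 to [(1S,4aS,8aS)-2,5,5,8a-tetramethyl-1,4,4a,5,6,7,8,8a-octahydronaphthalen-1-yl]methanol F6 (drimenol), which can be purified from any C9 epimer. I2, PPh3 and imidazole should convert it into (1S,4aS,8aS)-1-(iodomethyl)-2,5,5,8a-tetramethyl-1,4,4a,5,6,7,8,8a-octahydronaphthalene F7. Magnesium in THF should give {[(1S,4aS,8aS)-2,5,5,8a-tetramethyl-1,4,4a,5,6,7,8,8a-octahydronaphthalen-1-yl]methyl}magnesium iodide F8, and its coupling with bromide 17 under CuBr·SMe2 catalysis should give 19.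

3. Step 8. The process at risk is γ-deprotonation of the enone by the basic ylide, or no addition at a carbonyl flanked by the quaternary C10 and the C8 methyl. The fallback replaces ylide olefination by addition–elimination; it sets out from 12 and returns at 13. Me3SiCH2Li (THF, −78 → 0 °C), a small and weakly basic nucleophile, should add 1,2 to give (4aS,8aS)-2,5,5,8a-tetramethyl-1-[(trimethylsilyl)methyl]-1,4,4a,5,6,7,8,8a-octahydronaphthalen-1-ol F9, and KH in THF should bring about syn Peterson elimination to 13.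

**Further compounds**

F1 | step 3 | 2-methylcyclohexane-1,3-dione | CC1C(=O)CCCC1=O
F2 | step 3 | 2-methyl-2-(prop-2-en-1-yl)cyclohexane-1,3-dione | C=CCC1(C)C(=O)CCCC1=O
F3 | step 3 | (2R,3R)-3-hydroxy-2-methyl-2-(prop-2-en-1-yl)cyclohexan-1-one | O[C@@H]1CCCC(=O)[C@]1(C)CC=C
F4 | step 3 | (1R,2R)-2-methyl-3-(2-methylbut-3-en-2-yl)-2-(prop-2-en-1-yl)cyclohexane-1,3-diol (C3 epimers) | O[C@@H]1CCCC(O)(C(C)(C)C=C)[C@]1(C)CC=C
F5 | step 3 | (2S)-3-hydroxy-2-methyl-3-(2-methylbut-3-en-2-yl)-2-(prop-2-en-1-yl)cyclohexan-1-one (C3 epimers) | O=C1CCCC(O)(C(C)(C)C=C)[C@]1(C)CC=C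
F6 | step 11 | [(1S,4aS,8aS)-2,5,5,8a-tetramethyl-1,4,4a,5,6,7,8,8a-octahydronaphthalen-1-yl]methanol | OC[C@H]1C(C)=CC[C@H]2C(C)(C)CCC[C@]12C
F7 | step 11 | (1S,4aS,8aS)-1-(iodomethyl)-2,5,5,8a-tetramethyl-1,4,4a,5,6,7,8,8a-octahydronaphthalene | IC[C@H]1C(C)=CC[C@H]2C(C)(C)CCC[C@]12C
F8 | step 11 | {[(1S,4aS,8aS)-2,5,5,8a-tetramethyl-1,4,4a,5,6,7,8,8a-octahydronaphthalen-1-yl]methyl}magnesium iodide | I[Mg]C[C@H]1C(C)=CC[C@H]2C(C)(C)CCC[C@]12C
F9 | step 8 | (4aS,8aS)-2,5,5,8a-tetramethyl-1-[(trimethylsilyl)methyl]-1,4,4a,5,6,7,8,8a-octahydronaphthalen-1-ol (C1 epimers) | C[Si](C)(C)CC1(O)C(C)=CC[C@H]2C(C)(C)CCC[C@]12C
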